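The route rests on cutting the C3–C4 bond of the oxolane O1–C2–C3–C4–C5. Each half, ArCH(O)–CH(CH3), is a 1-arylallyl unit whose vinyl group has taken up hydrogen, so the ring unravels to an acyclic bis(1-arylallyl) ether, S at the veratryl carbon and R at the silyl-protected syringyl carbon. In one operation, hydrogen-atom transfer from a metal hydride to either vinyl group, 5-exo radical closure and reduction of the new primary radical create C3–C4, the ring and both methyl-bearing stereocentres; the pseudo-symmetry of the ring lets both initiation sites converge. The ether is assembled by iridium-catalysed branch-selective allylic etherification with a lipase-resolved allylic alcohol.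

Key step: step 8

Assumption: the (Ra,Rc,Rc) antipode of the binaphthyl bis(1-phenylethyl)phosphoramidite ligand is taken to give the R-configured branched ether from an (E)-3-arylallyl carbonate and an oxygen nucleophile, the usual sense for this catalyst family; the configuration of the diene is to be confirmed on the first run and the mirror-image ligand used if it proves otherwise.

Remark on the precursor: the phenol carries a triisopropylsilyl group rather than a smaller silyl group, because the diene is built with a nucleophilic metal alkoxide that could strip or transfer a less hindered aryl silyl ether; fluoride still removes it at the end.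

**Route**

Step 1
Reactants: 1 veratraldehyde (3,4-dimethoxybenzaldehyde); 2 vinylmagnesium bromide
Product: 3 rac-1-(3,4-dimethoxyphenyl)prop-2-en-1-ol
Conditions: 2 (1.2 equiv), THF, 0 °C; then aq. NH4Cl (no acid)
Reagents that add atoms: vinylmagnesium bromide (2), C=C[Mg]Br
Why: Grignard 1,2-addition to a non-enolisable aryl aldehyde should give the allylic alcohol cleanly, the stereocentre being left racemic and sorted out in step 2.

Step 2
Reactants: 3 rac-1-(3,4-dimethoxyphenyl)prop-2-en-1-ol
Product: 4 (S)-1-(3,4-dimethoxyphenyl)prop-2-en-1-ol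
Conditions: Novozym 435 (immobilised Candida antarctica lipase B), vinyl acetate, MTBE, 30 °C, stopped just past half conversion; chromatography on Et3N-washed silica
Reagents that add atoms: none
Why: Lipase-catalysed kinetic resolution by irreversible transesterification: with aryl as the large and vinyl as the medium substituent the enzyme should acetylate the R alcohol, so the S alcohol is selected (not created) as the unreacted enantiomer and its optical purity should rise as conversion passes one half.

Step 3
Reactants: 5 syringaldehyde (4-hydroxy-3,5-dimethoxybenzaldehyde)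
Product: 6 3,5-dimethoxy-4-(triisopropylsilyloxy)benzaldehyde
Conditions: TIPSCl, imidazole, DMF, rt to 40 °C
Reagents that add atoms: triisopropylsilyl chloride, CC(C)[Si](Cl)(C(C)C)C(C)C
Why: Imidazole-mediated O-silylation of an acidic phenol should proceed readily, and the bulky silyl ether flanked by two methoxy groups should survive the ylide, hydride, organolithium and alkoxide reagents of steps 4 to 7.

Step 4
Reactants: 6 3,5-dimethoxy-4-(triisopropylsilyloxy)benzaldehyde; 7 (carbethoxymethylene)triphenylphosphorane
Product: 8 ethyl (E)-3-[3,5-dimethoxy-4-(triisopropylsilyloxy)phenyl]prop-2-enoate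
Conditions: 7 (1.2 equiv), toluene, 80 °C
Reagents that add atoms: (carbethoxymethylene)triphenylphosphorane (7), CCOC(=O)C=P(c1ccccc1)(c1ccccc1)c1ccccc1
Why: Wittig olefination with a stabilised ylide under neutral, base-free conditions should give the E cinnamate and leave the aryl silyl ether untouched.

Step 5
Reactants: 8 ethyl (E)-3-[3,5-dimethoxy-4-(triisopropylsilyloxy)phenyl]prop-2-enoate
Product: 9 (E)-3-[3,5-dimethoxy-4-(triisopropylsilyloxy)phenyl]prop-2-en-1-ol
Conditions: DIBAL-H (2.3 equiv), CH2Cl2, −78 °C; Rochelle salt
Reagents that add atoms: none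
Why: DIBAL-H 1,2-reduction of an α,β-unsaturated ester should give the allylic alcohol without touching the alkene geometry or the silyl ether.

Step 6
Reactants: 9 (E)-3-[3,5-dimethoxy-4-(triisopropylsilyloxy)phenyl]prop-2-en-1-ol
Product: 11 tert-butyl (E)-3-[3,5-dimethoxy-4-(triisopropylsilyloxy)phenyl]prop-2-en-1-yl carbonate, via lithium cinnamyl alkoxide 10 (not isolated)
Conditions: n-BuLi (1.0 equiv), THF, −78 °C; then Boc2O, −78 to 0 °C; Et3N-washed silica
Reagents that add atoms: di-tert-butyl dicarbonate, CC(C)(C)OC(=O)OC(=O)OC(C)(C)C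
Why: Alkoxycarbonylation of the lithium alkoxide with Boc2O should give the tert-butyl carbonate, the leaving group of choice for alkoxide nucleophiles in iridium allylic substitution because the tert-butoxide it releases does not compete.

Step 7
Reactants: 4 (S)-1-(3,4-dimethoxyphenyl)prop-2-en-1-ol; 11 tert-butyl (E)-3-[3,5-dimethoxy-4-(triisopropylsilyloxy)phenyl]prop-2-en-1-yl carbonate
Product: 14 (S)-1-(3,4-dimethoxyphenyl)prop-2-en-1-yl (R)-1-[3,5-dimethoxy-4-(triisopropylsilyloxy)phenyl]prop-2-en-1-yl ether, via lithium (S)-alkoxide 12 (not isolated), via copper(I) (S)-alkoxide 13 (not isolated)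
Conditions: 4, n-BuLi (1.0 equiv), THF, 0 °C; CuI (1.0 equiv); then 11 (1.1 equiv), [Ir(cod)Cl]2 (2 mol %), (Ra,Rc,Rc)-binaphthyl bis(1-phenylethyl)phosphoramidite (4 mol %, preactivated with n-PrNH2), THF, rt; Et3N-washed silica
Reagents that add atoms: none
Why: Iridium-catalysed asymmetric allylic etherification: the cyclometalated Ir–phosphoramidite ionises the carbonate to a π-allyl complex that the soft copper alkoxide should attack at the aryl-bearing terminus, the ligand antipode setting the R configuration of the new ether carbon under catalyst control, while the S carbinol carbon of 4 only lends its oxygen and cannot epimerise.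

Step 8
Reactants: 14 (S)-1-(3,4-dimethoxyphenyl)prop-2-en-1-yl (R)-1-[3,5-dimethoxy-4-(triisopropylsilyloxy)phenyl]prop-2-en-1-yl ether
Product: 15 (2S,3S,4R,5R)-2-(3,4-dimethoxyphenyl)-5-[3,5-dimethoxy-4-(triisopropylsilyloxy)phenyl]-3,4-dimethyloxolane
Conditions: Mn(dpm)3 (10 mol %), PhSiH3 (2.5 equiv), t-BuOOH (1.5 equiv), i-PrOH, 0.01 M, rt, Ar
Reagents that add atoms: none
Why: A manganese(III) hydride formed from Mn(dpm)3, PhSiH3 and i-PrOH transfers a hydrogen atom to the terminal CH2 of either vinyl group; the secondary radical at C3 (or C4) adds to the inner carbon of the other vinyl group, and the primary radical that results takes a second hydrogen atom (from Mn–H or silane) and becomes the second methyl group. The closest known reaction type is the metal-hydride HAT reductive cyclisation of 1,6-dienes, that is, radical hydrogenation conditions intercepted by a hexenyl-type radical closure. The oxolane closes in the 5-exo-trig mode of a 3-oxa-5-hexenyl radical, a closure that should outrun 6-endo attack and, at high dilution with only catalytic metal hydride present, reduction of the open-chain radical. C2 and C5 are already set, and since their S,R pairing lets both aryl groups lie pseudo-equatorial in the chair-like transition state, the acceptor vinyl group should react on the face that puts its CH2 trans to the neighbouring aryl group, which fixes the stereocentre formed at the acceptor carbon. The radical carbon is planar and should turn its methyl group away from its own neighbouring aryl group and cis to the incoming CH2, the usual preference of 1-substituted hexenyl radicals, which fixes the second new stereocentre and gives 2,3-trans, 3,4-cis, 4,5-trans. The selectivity needed is this diastereocontrol plus indifference to the initiation site, and both come from the substrate: the two vinyl groups are related by the pseudo-symmetry of O1–C2–C3–C4–C5 and lead to the same product, while the ethers, arenes and aryl silyl ether do not react with the metal hydride.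

Step 9
Reactants: 15 (2S,3S,4R,5R)-2-(3,4-dimethoxyphenyl)-5-[3,5-dimethoxy-4-(triisopropylsilyloxy)phenyl]-3,4-dimethyloxolane
Product: 16 4-[(2R,3R,4S,5S)-5-(3,4-dimethoxyphenyl)-3,4-dimethyloxolan-2-yl]-2,6-dimethoxyphenol (target)
Conditions: TBAF (1.2 equiv), AcOH (1.2 equiv), THF, 0 °C
Reagents that add atoms: none
Why: Fluoride-induced desilylation of the aryl silyl ether, driven by Si–F bond formation and buffered so that the electron-rich phenoxide is not left exposed, should free the phenol without touching the benzylic ether stereocentres.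

**Compound list**

1 | veratraldehyde (3,4-dimethoxybenzaldehyde) | COc1ccc(C=O)cc1OC | starting material
2 | vinylmagnesium bromide | C=C[Mg]Br | starting material
3 | rac-1-(3,4-dimethoxyphenyl)prop-2-en-1-ol | COc1ccc(cc1OC)C(O)C=C | intermediate
4 | (S)-1-(3,4-dimethoxyphenyl)prop-2-en-1-ol | COc1ccc(cc1OC)[C@H](C=C)O | intermediate
5 | syringaldehyde (4-hydroxy-3,5-dimethoxybenzaldehyde) | COc1cc(C=O)cc(OC)c1O | starting material
6 | 3,5-dimethoxy-4-(triisopropylsilyloxy)benzaldehyde | COc1cc(C=O)cc(OC)c1O[Si](C(C)C)(C(C)C)C(C)C | intermediate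
7 | (carbethoxymethylene)triphenylphosphorane | CCOC(=O)C=P(c1ccccc1)(c1ccccc1)c1ccccc1 | starting material
8 | ethyl (E)-3-[3,5-dimethoxy-4-(triisopropylsilyloxy)phenyl]prop-2-enoate | CCOC(=O)/C=C/c1cc(OC)c(O[Si](C(C)C)(C(C)C)C(C)C)c(OC)c1 | intermediate
9 | (E)-3-[3,5-dimethoxy-4-(triisopropylsilyloxy)phenyl]prop-2-en-1-ol | OC/C=C/c1cc(OC)c(O[Si](C(C)C)(C(C)C)C(C)C)c(OC)c1 | intermediate
10 | lithium (E)-3-[3,5-dimethoxy-4-(triisopropylsilyloxy)phenyl]prop-2-en-1-olate | [Li]OC/C=C/c1cc(OC)c(O[Si](C(C)C)(C(C)C)C(C)C)c(OC)c1 | intermediate (not isolated)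
11 | tert-butyl (E)-3-[3,5-dimethoxy-4-(triisopropylsilyloxy)phenyl]prop-2-en-1-yl carbonate | CC(C)(C)OC(=O)OC/C=C/c1cc(OC)c(O[Si](C(C)C)(C(C)C)C(C)C)c(OC)c1 | intermediate
12 | lithium (S)-1-(3,4-dimethoxyphenyl)prop-2-en-1-olate | COc1ccc(cc1OC)[C@H](C=C)O[Li] | intermediate (not isolated)
13 | copper(I) (S)-1-(3,4-dimethoxyphenyl)prop-2-en-1-olate | COc1ccc(cc1OC)[C@H](C=C)O[Cu] | intermediate (not isolated)
14 | (S)-1-(3,4-dimethoxyphenyl)prop-2-en-1-yl (R)-1-[3,5-dimethoxy-4-(triisopropylsilyloxy)phenyl]prop-2-en-1-yl ether | COc1ccc(cc1OC)[C@H](C=C)O[C@@H](c2cc(OC)c(O[Si](C(C)C)(C(C)C)C(C)C)c(OC)c2)C=C | intermediate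
15 | (2S,3S,4R,5R)-2-(3,4-dimethoxyphenyl)-5-[3,5-dimethoxy-4-(triisopropylsilyloxy)phenyl]-3,4-dimethyloxolane (aryl groups cis, methyl groups cis, each methyl trans to its neighbouring aryl) | COc1ccc(cc1OC)[C@@H]2[C@@H](C)[C@@H](C)[C@H](c3cc(OC)c(O[Si](C(C)C)(C(C)C)C(C)C)c(OC)c3)O2 | intermediate
16 | 4-[(2R,3R,4S,5S)-5-(3,4-dimethoxyphenyl)-3,4-dimethyloxolan-2-yl]-2,6-dimethoxyphenol | COc1ccc([C@H]2O[C@@H](c3cc(OC)c(O)c(OC)c3)[C@H](C)[C@@H]2C)cc1OC | target

**Step count and risks**

Total step count: 9. Longest linear sequence: 7 steps (5 → 6 → 8 → 9 → 11 → 14 → 15 → 16, steps 3 to 9).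

Steps most likely to fail:

1. Step 8. The open-chain secondary radical may be reduced before it closes, which would hydrogenate the vinyl groups without forming C3–C4. The methyl orientation at the radical carbon may be incompletely controlled, giving 3,4-trans isomers. Hydrogen abstraction from the doubly activated ether C–H may also compete. Fallback: setting out from 14, a sulfanyl-radical addition–cyclisation (PhSH, AIBN, slow addition, benzene, 80 °C) replaces the hydride-initiated closure. The thiyl radical adds reversibly to the terminus of either vinyl group, the same 5-exo chair closure follows and the primary radical takes hydrogen from the thiol. This should give the regioisomeric pair 2-(3,4-dimethoxyphenyl)-5-[3,5-dimethoxy-4-(triisopropylsilyloxy)phenyl]-4-methyl-3-[(phenylsulfanyl)methyl]oxolane F1 and 2-(3,4-dimethoxyphenyl)-5-[3,5-dimethoxy-4-(triisopropylsilyloxy)phenyl]-3-methyl-4-[(phenylsulfanyl)methyl]oxolane F2, both with the substituent arrangement of 15. Reductive desulfurisation of the mixture (Raney nickel, EtOH, rt) turns each CH2SPh into CH3 and converges on 15, where the route is rejoined.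

2. Step 7. The hindered secondary alkoxide may attack slowly, so that the unsubstituted allyl terminus is attacked (linear ether); double stereodifferentiation may work against the catalyst; or the electron-rich carbonate may ionise prematurely. Fallback: the roles of the two halves are exchanged so that the other C–O bond is formed. Setting out from 6, addition of 2 (THF, 0 °C) should give racemic 1-[3,5-dimethoxy-4-(triisopropylsilyloxy)phenyl]prop-2-en-1-ol F3. The lipase and vinyl acetate of step 2 should acetylate its R enantiomer to (R)-1-[3,5-dimethoxy-4-(triisopropylsilyloxy)phenyl]allyl acetate F4, which is separated from the unreacted S alcohol and deacetylated with DIBAL-H (CH2Cl2, −78 °C) to (R)-1-[3,5-dimethoxy-4-(triisopropylsilyloxy)phenyl]prop-2-en-1-ol F5. Purchased (E)-3-(3,4-dimethoxyphenyl)prop-2-en-1-ol F6 is converted as in step 6, by way of its lithium alkoxide F7, into tert-butyl (E)-3-(3,4-dimethoxyphenyl)allyl carbonate F8. F5 is then turned into its lithium alkoxide F9 and its copper(I) alkoxide F10 and coupled with F8 as in step 7, but with the mirror-image (Sa,Sc,Sc) ligand, which should now set the S veratryl carbon. The product is 14, where the route is rejoined.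

3. Step 2. The enzyme may discriminate the enantiomers incompletely with vinyl as the smaller group, or acylate slowly, so that the alcohol is recovered with too low an optical purity or mass. Fallback: setting out from 1, a catalytic enantioselective vinyl transfer (salt-free divinylzinc prepared from 2 and ZnCl2, catalytic (−)-3-exo-(dimethylamino)isoborneol, toluene, 0 °C) should, by analogy with dialkylzinc additions, attack the Si face and give 4 directly. The route is rejoined at 4 and no new compound is made (F0).

Further compounds

F1 | step 8 | 2-(3,4-dimethoxyphenyl)-5-[3,5-dimethoxy-4-(triisopropylsilyloxy)phenyl]-4-methyl-3-[(phenylsulfanyl)methyl]oxolane, substituents arranged as in 15 | COc1ccc(cc1OC)[C@@H]2[C@@H](CSc4ccccc4)[C@@H](C)[C@H](c3cc(OC)c(O[Si](C(C)C)(C(C)C)C(C)C)c(OC)c3)O2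
F2 | step 8 | 2-(3,4-dimethoxyphenyl)-5-[3,5-dimethoxy-4-(triisopropylsilyloxy)phenyl]-3-methyl-4-[(phenylsulfanyl)methyl]oxolane, substituents arranged as in 15 | COc1ccc(cc1OC)[C@@H]2[C@@H](C)[C@@H](CSc4ccccc4)[C@H](c3cc(OC)c(O[Si](C(C)C)(C(C)C)C(C)C)c(OC)c3)O2
F3 | step 7 | rac-1-[3,5-dimethoxy-4-(triisopropylsilyloxy)phenyl]prop-2-en-1-ol | COc1cc(cc(OC)c1O[Si](C(C)C)(C(C)C)C(C)C)C(O)C=C
F4 | step 7 | (R)-1-[3,5-dimethoxy-4-(triisopropylsilyloxy)phenyl]allyl acetate | COc1cc(cc(OC)c1O[Si](C(C)C)(C(C)C)C(C)C)[C@@H](C=C)OC(C)=O
F5 | step 7 | (R)-1-[3,5-dimethoxy-4-(triisopropylsilyloxy)phenyl]prop-2-en-1-ol | COc1cc(cc(OC)c1O[Si](C(C)C)(C(C)C)C(C)C)[C@@H](C=C)O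
F6 | step 7 | (E)-3-(3,4-dimethoxyphenyl)prop-2-en-1-ol (purchased) | COc1ccc(/C=C/CO)cc1OC
F7 | step 7 | lithium (E)-3-(3,4-dimethoxyphenyl)prop-2-en-1-olate | COc1ccc(/C=C/CO[Li])cc1OC
F8 | step 7 | tert-butyl (E)-3-(3,4-dimethoxyphenyl)allyl carbonate | COc1ccc(/C=C/COC(=O)OC(C)(C)C)cc1OC
F9 | step 7 | lithium (R)-1-[3,5-dimethoxy-4-(triisopropylsilyloxy)phenyl]prop-2-en-1-olate | COc1cc(cc(OC)c1O[Si](C(C)C)(C(C)C)C(C)C)[C@@H](C=C)O[Li]
F10 | step 7 | copper(I) (R)-1-[3,5-dimethoxy-4-(triisopropylsilyloxy)phenyl]prop-2-en-1-olate | COc1cc(cc(OC)c1O[Si](C(C)C)(C(C)C)C(C)C)[C@@H](C=C)O[Cu]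
F0 | step 2 | none | none
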